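Count what the partner pays for before you decide whether to raise Friday's charge to Sunday's.

| flask | substrate | partner | remark | time |
|---|---|---|---|---|
| cedar | 2 M | 1 M | run made earlier |  |
| maple | 2 M | 1.8 M | run made earlier |  |
| Friday's | 2.0 M | 2.00 M |  | 30 min |
| Sunday's | 2.0 M | 2.40 M |  | 30 min |

| run | time / min | intermediate A / % | intermediate B / % | product / % | substrate / % |
|---|---|---|---|---|---|
| cedar | 3.00 | 5 | 2 | 0 | 88 |
| cedar | 6.00 | 15 | 2 | 0 | 82 |
| cedar | 10.0 | 15 | 4 | 0 | 78 |
| cedar | 12.0 | 13 | 4 | 0 | 74 |
| cedar | 15.0 | 13 | 2 | 0 | 69 |
| maple | 1.33 | 7 | 0 | 0 | 93 |
| maple | 4.00 | 19 | 1 | 0 | 80 |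
| maple | 8.00 | 25 | 8 | 2 | 68 |
| maple | 10.0 | 22 | 6 | 0 | 61 |
| maple | 15.0 | 24 | 14 | 4 | 55 |

(standard deviation of a reading: 2 percentage points)

- the earlier runs were read with a standard deviation of 2 percentage points
- a reading of intermediate A is of its free form alone

- which of these there is most of at the end, counted by the substrate in it, Friday's (intermediate B / product / intermediate A / substrate)
- which of these there is most of at the end, counted by the substrate in it, Sunday's (intermediate B / product / intermediate A / substrate)
- the largest of these amounts at the end, in percent of the substrate charged, Friday's
- the largest of these amounts at the end, in percent of the substrate charged, Sunday's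

My reckoning takes each substrate lost to use one partner in making intermediate A, and each intermediate A passing on to intermediate B to use a second. Maple's last reading, at 15.0 min, then gives 1.40 for the quantity I carry, the partner bill n, the partner used per substrate lost, which is one plus intermediate B and product over substrate lost.

Let s and b be the substrate and partner concentrations, with ds/dt = −ksb. For constant n, b = ns + Δ, where Δ is the partner charge less n times the substrate charge, and ln(b/s) then moves linearly in time with slope kΔ. Maple gives k = 0.0404 M⁻¹ min⁻¹. Cedar, with its own bill of 1.06, gives 0.0418 M⁻¹ min⁻¹, close to maple's value; both are read from scattered readings. The two bills differ, and I carry maple's because its partner charge stands nearer to Friday's than cedar's does.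

The bill on the substrate charge is 2.80 M, more than Sunday's partner charge, so partner is the limiting reagent in both flasks. At this bill, I reckon substrate to stop near 28.6% on Friday's and 14.3% on Sunday's. At 30 min I expect 39.2% on Friday's and 30.3% on Sunday's. For Sunday's I reckon intermediate B and product together at 27.9%, less than my substrate figure, and maple's intermediate A reading of 25% at 8.00 min is less too. For Friday's the same sum is 24.3%, again less than my substrate figure. I therefore expect substrate to lead on both days, with the extra partner removing 8.9 percentage points more of it, so I would charge Sunday's.

The forecast names substrate for Friday's at 34% (29% to 40%), below my figure, and substrate for Sunday's at 29% (24% to 35%). In its words: “Substrate probably still leads on both days, but Sunday is close to a tie with B.”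

The flask gives substrate at 37.4% on Friday's and substrate at 29.8% on Sunday's, so the forecast stands.

    intermediate A ⇌ intermediate C (K = 0.350, k = 0.0512 min⁻¹)
    partner + intermediate A → intermediate B (k = 0.0514 M⁻¹ min⁻¹)
    intermediate A ⇌ intermediate D (K = 0.801, k = 0.0247 min⁻¹)
    substrate + partner → intermediate A (k = 0.0406 M⁻¹ min⁻¹)
    intermediate B → product (k = 0.0365 min⁻¹)

At 30 min the bill, partner used over substrate lost, stands at 1.37 on Friday's and 1.44 on Sunday's. Intermediates C and D, holding 7.58% and 10.3% on Friday's, take no partner in the scheme. Now take the neighbouring flask, Friday's with 0.50 M of substrate. Here Δ turns positive, 1.30 M, and the same k and bill give 14.5% of substrate at 30 min. That flask holds 14.6% of its substrate, with 66% of its partner left.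

The earlier runs and the new flask are calculated with made-up constants; scatter was added.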